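Target and second product draw on the same reagent, so I asked what share of the reagent target gets in each of these flasks.

| setting | amber | violet | teal | blue | north-east | east | north-west | south-west | north |
|---|---|---|---|---|---|---|---|---|---|
| starting material | 0.10 M | 0.10 M | 0.10 M | 0.10 M | 0.10 M | 0.10 M | 0.10 M | 0.10 M | 0.10 M |
| second substrate | 0.20 M | 0.10 M | 0.40 M | 0.20 M | 0.200 M | 0.200 M (fed, over 50 h) | 0.200 M | 0.200 M | 0.200 M |
| reagent | 0.060 M | 0.060 M | 0.060 M | 0.030 M | 0.0600 M (fed, over 50 h) | 0.0600 M | 0.0600 M (fed, over 12 h) | 0.0600 M | 0.0600 M (in portions, 2, over 50 h) |
| free catalyst | 2.5 mM | 2.5 mM | 2.5 mM | 2.5 mM | 2.5 mM | 2.5 mM | 2.5 mM | 2.5 mM | 2.5 mM |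
| remark | run made earlier | run made earlier | run made earlier | run made earlier | all else is in the flask from the start; the feed brings no volume worth counting | all else is in the flask from the start; the feed brings no volume worth counting | all else is in the flask from the start; the feed brings no volume worth counting | everything together at the start | first portion at the start, last at 50 h |
| time |  |  |  |  | 2.5 d | 2.5 d | 2.5 d | 2.5 d | 2.5 d |

amber run (percent of the starting material charged): time / h: target / % = 2.50: 1; 8.00: 4; 12.0: 5; 20.0: 6; 30.0: 9; 40.0: 10

violet run (percent of the starting material charged): time / d: target / % = 0.500: 5; 1.04: 14; 1.67: 15; 2.08: 19; 2.50: 21; 3.00: 20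

teal run (percent of the starting material charged): time / d: target / % = 0.208: 2; 0.625: 1; 1.04: 8; 1.67: 7; 2.50: 5; 3.00: 8

blue run (percent of the starting material charged): time / d: target / % = 0.250: 1; 0.417: 1; 0.833: 4; 1.67: 6; 3.00: 7

(each reading ± 1.5 percentage points)

- the numbers in the tables scatter by 1.5 percentage points (one standard deviation)
- steps thought possible: starting material + free catalyst <-> catalyst intermediate A; reagent + catalyst intermediate A -> free catalyst + target; second substrate + free catalyst <-> catalyst intermediate B; reagent + catalyst intermediate B -> free catalyst + second product; catalyst intermediate B -> spent catalyst

- the flask with the highest amount of target, in percent of the starting material charged ("all alike" if they lie within 1.5 percentage points) (north-east / east / north-west / south-west / north / all alike)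
- final target, as a percentage of the starting material charged, in north-east
- final target, as a percentage of the starting material charged, in east
- final target, as a percentage of the starting material charged, in north-west
- final target, as a percentage of the starting material charged, in south-west
- final target, as a percentage of the starting material charged, in north

I took both catalyst bindings as fast and reversible against the reagent steps, so that each intermediate stands in proportion to its substrate times free catalyst. Reagent and free catalyst then cancel from the ratio of the two product rates, which becomes a selectivity factor times starting material over second substrate. With starting material staying near 0.10 M, I read that ratio from violet. If its reagent was used up, the 21% of target at 2.50 d stands against the rest of the reagent as second product, a ratio of 0.538 at 0.10 M of second substrate. That reading gave 0.0538 M, and this c× is the second-substrate level at which target and second product form at equal rates. The share of reagent going to target is then c×/(c× + second substrate).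

Teal and blue checked this within the scatter of 1.5 percentage points: with its reagent used up, teal should reach 7.12% and read 8%, while blue should reach 6.36% and read 7%.

South-west stands above c× from the start, with a share of 21.2%, so spending its whole reagent charge gives 12.7% of target. Reagent feeding leaves that share as it is, so I put north-east, north-west and north at or below that figure, according to how much late reagent stays unused. East differs: counting its second substrate from the feed, with none consumed, I had it below c× for the first 13.5 h of the 50 h feed. Averaging the share over that steady rise, with the reagent charge spent evenly and completely, gave 41.7%, hence 25.0% of target in east by my reckoning.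

The forecast also chose east, but at 30%, above my figure, adding of that value, “Its value depends on unknown binding constants”. It gave 9% for north-east, 10.5% for north-west, 11% for south-west and 8% for north.

    starting material + free catalyst ⇌ catalyst intermediate A (K = 5.30 L mol⁻¹, k = 270 L mol⁻¹ h⁻¹)
    reagent + catalyst intermediate A → free catalyst + target (k = 19.0 L mol⁻¹ h⁻¹)
    second substrate + free catalyst ⇌ catalyst intermediate B (K = 6.50 L mol⁻¹, k = 210 L mol⁻¹ h⁻¹)
    reagent + catalyst intermediate B → free catalyst + second product (k = 24.0 L mol⁻¹ h⁻¹)
    catalyst intermediate B → spent catalyst (k = 0.0160 h⁻¹)

East gave 21.3%, the highest of the flasks and 8.7 points under the forecast, while north-east gave 8.57%, north-west 11.7%, south-west 12.4% and north 7.75%; east still held 22.5% of its reagent charge and had formed 0.0252 M of second product. Target in east thus took 45.8% of the reagent spent, against my 41.7%. The neighbour of north charged with 0.050 M of second substrate starts below c× and ends with 76.3% of that charge, so the level midway between gives a share of 55.0%, and with 15.3% of target beside 0.0112 M of second product that neighbour's share over its whole run was 57.7%.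

The numbers in the tables are calculated with made-up constants, and the scatter is random.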